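**Strategy.** The ten-membered carbocycle (C1–C10) is disconnected at C4–C5 and C6–C7, so that C5–C6 becomes acetylene and C4 and C7 become aldehydes of an open-chain precursor hung on a carvone-derived cyclohexene. In the key step ethynylenedimagnesium dibromide adds twice to dialdehyde 25, making both bonds and closing the ring as a cyclodecyne; the symmetric two-carbon linchpin makes the order of the two additions immaterial. The step exploits the 1,4-dioxygenated C4–C5–C6–C7 segment shared by the ten-membered ring and the tetrahydropyran (O, C4–C8): the derived yne-dione takes up C16 by cuprate addition and then folds into the 4,8-ether bridge by hemiketalisation and reduction.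

Key step: step 20

Remark: all intermediates carry the briarane locants of the target (C1–C20; C15 = methyl on C1, C16 = one-carbon substituent on C5, C18 = methyl on C17, C19 = lactone carbonyl, C20 = methyl on C11). Aldehyde 2 and stannane 16 are taken as catalogue compounds.

Step 1
Reactants: 1 (S)-carvone; 2 3-[(4-methoxybenzyl)oxy]propanal
Product: 3 aldol adduct
Conditions: LiN(iPr)2, THF, −78 °C; then 2; aq. NH4Cl
Reagents that add atoms: none
Why: Aldol addition of the kinetic α'-lithium enolate of carvone should occur anti to the isopropenyl group on C14; the two new centres are erased or reset in steps 2 and 3.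

Step 2
Reactants: 3 aldol adduct
Product: 4 β-diketone
Conditions: Dess–Martin periodinane, NaHCO3, CH2Cl2, 0 °C to rt
Reagents that add atoms: none
Why: Dess–Martin oxidation of a β-hydroxy ketone should give the 2-acyl enone without retro-aldol cleavage.

Step 3
Reactants: 4 β-diketone
Product: 5 methylated diketone
Conditions: K2CO3, MeI, acetone, rt
Reagents that add atoms: iodomethane, CI
Why: C-alkylation of the β-diketone enolate; iodomethane should approach C1 anti to the vicinal isopropenyl group, leaving C15 trans and the C2 acyl chain cis to it, as the target requires.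

Step 4
Reactants: 5 methylated diketone
Product: 7 C14 acetate, via methoxy hydroperoxide 6 (not isolated)
Conditions: O3, CH2Cl2/MeOH, −78 °C; then Ac2O, Et3N, DMAP (cat.), 0 °C to rt
Reagents that add atoms: ozone, [O-][O+]=O; methanol, CO
Why: Ozonolysis of the electron-rich 1,1-disubstituted alkene (enone and arene react more slowly) and Criegee rearrangement of the acetylated hydroperoxide should turn the isopropenyl group into an acetate with retention at C14.

Step 5
Reactants: 7 C14 acetate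
Product: 8 C14 alcohol
Conditions: AcCl (0.2 equiv), MeOH, 0 °C to rt
Reagents that add atoms: none
Why: Acid-catalysed transesterification removes the acetate without forming the C14 alkoxide, which would open the ring by retro-aldol cleavage of C14–C1; the PMB ether is stable.

Step 6
Reactants: 8 C14 alcohol
Product: 9 syn-1,3-diol
Conditions: Et2BOMe, THF/MeOH, −78 °C; NaBH4; AcOH/MeOH work-up
Reagents that add atoms: none
Why: Narasaka–Prasad reduction; the boron chelate between the C14 hydroxyl and the non-conjugated C2 ketone should take hydride on its exo face and give the 1,3-syn diol, that is (2R), while the hindered enone is untouched.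

Step 7
Reactants: 9 syn-1,3-diol
Product: 10 bis-TBS ether
Conditions: TBSOTf, 2,6-lutidine, CH2Cl2, −78 to 0 °C
Reagents that add atoms: tert-butyldimethylsilyl trifluoromethanesulfonate, CC(C)(C)[Si](C)(C)OS(=O)(=O)C(F)(F)F
Why: Silyl triflate silylation protects both hindered secondary alcohols under a non-nucleophilic base and so avoids retro-aldol of the β-hydroxy ketone.

Step 8
Reactants: 10 bis-TBS ether
Product: 11 epoxy ketone
Conditions: 30 % H2O2, NaOH (cat.), MeOH, 0 °C
Reagents that add atoms: hydrogen peroxide, OO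
Why: Weitz–Scheffer epoxidation; hydroperoxide should add to C12 anti to the axial C14 silyloxy group (as with carvone), placing the epoxide on the face opposite to it.

Step 9
Reactants: 11 epoxy ketone
Product: 12 allylic alcohol
Conditions: N2H4·H2O, AcOH, MeOH, 0 °C to rt
Reagents that add atoms: none
Why: Wharton transposition of the α,β-epoxy ketone via its hydrazone gives the C10=C11 alkene and keeps the C12–O bond, so the hydroxyl sits trans to the C14 oxygen.

Step 10
Reactants: 12 allylic alcohol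
Product: 13 allyloxyacetamide
Conditions: NaH, BrCH2C(O)N(OMe)Me, Bu4NI (cat.), THF/DMF, 0 °C to rt
Reagents that add atoms: 2-bromo-N-methoxy-N-methylacetamide, CON(C)C(=O)CBr
Why: Williamson etherification of the sodium alkoxide with a reactive α-bromo amide.

Step 11
Reactants: 13 allyloxyacetamide
Product: 14 α-hydroxy Weinreb amide
Conditions: LiN(iPr)2, THF, −78 to 0 °C; aq. NH4Cl
Reagents that add atoms: none
Why: [2,3]-Wittig rearrangement of the amide enolate; the C9–C10 bond forms suprafacially on the face vacated by the C12 oxygen (sets C10), the amide group sits exo in the envelope transition state away from the axial C15 methyl (sets C9 as in the target), and C11=C12 is generated.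

Step 12
Reactants: 14 α-hydroxy Weinreb amide
Product: 15 C9 naphthylmethyl ether
Conditions: 2-(bromomethyl)naphthalene, Ag2O, CH2Cl2, 4 Å sieves, rt
Reagents that add atoms: 2-(bromomethyl)naphthalene, BrCc1ccc2ccccc2c1
Why: O-alkylation with Ag2O is mild enough to leave the α-centre C9 intact; the 2-naphthylmethyl ether later acts as chelating group and survives PMB removal.

Step 13
Reactants: 16 tributyl(iodomethyl)stannane; 17 4-methoxybenzyl alcohol
Product: 18 tributyl{[(4-methoxybenzyl)oxy]methyl}stannane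
Conditions: NaH, THF/DMF, 0 °C to rt
Reagents that add atoms: none
Why: Williamson etherification of the primary iodide.

Step 14
Reactants: 15 C9 naphthylmethyl ether; 18 tributyl{[(4-methoxybenzyl)oxy]methyl}stannane
Product: 19 α,α'-dialkoxy ketone
Conditions: 18, n-BuLi, THF, −78 °C; then 15, −78 °C; aq. NH4Cl
Reagents that add atoms: none
Why: Tin–lithium exchange gives the alkoxymethyllithium, which adds once to the Weinreb amide (stable chelated adduct) and installs C7 at the alcohol oxidation level.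

Step 15
Reactants: 20 tert-butyl propanoate
Product: 21 (E)-silyl ketene acetal
Conditions: LiN(iPr)2, THF, −78 °C; Me3SiCl
Reagents that add atoms: chlorotrimethylsilane, C[Si](C)(C)Cl
Why: Kinetic enolisation under Ireland conditions and O-silylation.

Step 16
Reactants: 19 α,α'-dialkoxy ketone; 21 (E)-silyl ketene acetal
Product: 22 tertiary alcohol
Conditions: TiCl4, CH2Cl2, −78 °C; then 21; aq. NaHCO3
Reagents that add atoms: none
Why: Chelation-controlled Mukaiyama aldol addition; TiCl4 bridges the C8 carbonyl and the C9 ether oxygen so that the nucleophile adds anti to C10 (sets C8), and the open antiperiplanar transition state is expected to give the syn relation of C8–OH and C18.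

Step 17
Reactants: 22 tertiary alcohol
Product: 23 C8 triethylsilyl ether
Conditions: Et3SiOTf, 2,6-lutidine, CH2Cl2, 0 °C
Reagents that add atoms: triethylsilyl trifluoromethanesulfonate, CC[Si](CC)(CC)OS(=O)(=O)C(F)(F)F
Why: Silyl triflate silylation of the tertiary alcohol prevents its later 5-endo addition to the ynone.

Step 18
Reactants: 23 C8 triethylsilyl ether
Product: 24 C4,C7-diol
Conditions: DDQ (2.4 equiv), CH2Cl2/pH 7 buffer, 0 °C
Reagents that add atoms: none
Why: Oxidative cleavage of both PMB ethers; the less electron-rich 2-naphthylmethyl ether reacts more slowly and should be retained.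

Step 19
Reactants: 24 C4,C7-diol
Product: 25 dialdehyde
Conditions: Dess–Martin periodinane, NaHCO3, CH2Cl2, rt
Reagents that add atoms: none
Why: Dess–Martin oxidation of both primary alcohols under buffered conditions.

Step 20
Reactants: 25 dialdehyde
Product: 28 macrocyclic yne-diol, via C4 mono-adduct 26 (not isolated), via C7 mono-adduct 27 (not isolated)
Conditions: HC≡CH, EtMgBr (2 equiv), THF, 0 °C (gives BrMgC≡CMgBr); reagent and 25 added together over 10 h to THF (final 2 mM), 0 °C to rt; aq. NH4Cl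
Reagents that add atoms: acetylene, C#C
Why: Two alkynyl Grignard additions of the acetylene bis-Grignard reagent: the first, intermolecular one gives alkoxide-acetylide 26 or 27, and the second closes the ring. The closest known reactions are the but-2-yne-1,4-diol synthesis from this reagent with two carbonyl compounds and the intramolecular acetylide–aldehyde closure of ten-membered carbocycles. The ten-membered ring closes by 10-exo-trig addition to the remaining carbonyl and holds the linear C4–C5≡C6–C7 unit as a cyclodecyne, the trans-disposed C2 and C9 arms on the cyclohexene bringing the termini together. Because the reagent is symmetric, both orders of addition give 28, so no chemoselectivity between the two aldehydes is needed. The selectivity that is needed, cyclisation over oligomerisation or double capping, rests on 1:1 stoichiometry and slow addition at high dilution. The new carbinol centres C4 and C7 form without control and are erased in step 21.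

Step 21
Reactants: 28 macrocyclic yne-diol
Product: 29 yne-dione
Conditions: Dess–Martin periodinane, NaHCO3, CH2Cl2, 0 °C
Reagents that add atoms: none
Why: Dess–Martin oxidation of both propargylic alcohols removes the two uncontrolled centres.

Step 22
Reactants: 29 yne-dione
Product: 30 (Z)-ene-dione
Conditions: Me2CuLi (from CuI and MeLi, 1.1 equiv), THF, −78 °C; aq. NH4Cl/NH3
Reagents that add atoms: lithium dimethylcuprate, [Li+].C[Cu-]C
Why: Syn carbocupration (conjugate addition) of the ynone; methyl should go to C5, the alkyne terminus remote from the fully substituted C8, and protonation gives the ene-dione with C4 and C7 cis.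

Step 23
Reactants: 30 (Z)-ene-dione
Product: 32 bridged hemiketal, via hydroxy ene-dione 31 (not isolated)
Conditions: HF·pyridine, pyridine, THF, 0 °C
Reagents that add atoms: none
Why: The tertiary triethylsilyl ether is cleaved faster than the secondary TBS ethers, and the freed C8 hydroxyl adds 6-exo-trig to the C4 ketone to give the Achmatowicz-type hemiketal.

Step 24
Reactants: 32 bridged hemiketal
Product: 33 bridged pyranone
Conditions: Et3SiH, BF3·OEt2, CH2Cl2, −78 to −40 °C
Reagents that add atoms: none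
Why: Kishi reduction (ionic hydrogenation); the bridgehead oxocarbenium ion of the bicyclo[5.3.1] system is reduced by the silane and the bridge dictates the configuration at C4.

Step 25
Reactants: 33 bridged pyranone
Product: 34 α-chloro ketone
Conditions: LiN(SiMe3)2, THF, −78 °C; N-chlorosuccinimide, −78 °C; aq. NH4Cl
Reagents that add atoms: N-chlorosuccinimide, O=C1CCC(=O)N1Cl
Why: γ-Deprotonation of the β-methyl enone (C8 carries no hydrogen) gives the extended dienolate, which should be chlorinated at the α-carbon C6 on the face opposite the C3/C9 bridge (equatorial chloride), moving the double bond to C5=C16.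

Step 26
Reactants: 34 α-chloro ketone
Product: 35 diacetate
Conditions: Ac2O, Cu(OTf)2 (5 mol %), CH2Cl2, rt
Reagents that add atoms: acetic anhydride, CC(=O)OC(C)=O
Why: Lewis-acid-catalysed direct exchange of silyl ethers for acetates avoids base, which could epimerise C6 or conjugate the β,γ-enone.

Step 27
Reactants: 35 diacetate
Product: 36 C9 alcohol
Conditions: DDQ, CH2Cl2/H2O, rt
Reagents that add atoms: none
Why: Oxidative cleavage of the 2-naphthylmethyl ether by DDQ.

Step 28
Reactants: 36 C9 alcohol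
Product: 38 target CNP0198838.2, via hydroxy ester 37 (not isolated)
Conditions: Me4NBH(OAc)3, MeCN/AcOH, −30 °C; then CF3CO2H, CH2Cl2, 0 °C
Reagents that add atoms: none
Why: Evans–Saksena reduction; the acetoxyborohydride bound to the C9 hydroxyl should deliver hydride to the bridge face of the C7 ketone (C7 hydroxyl cis to the C17 side chain), and acid then cleaves the tert-butyl ester and closes the cis-fused γ-lactone.

**Compound list**

1 | (S)-(+)-carvone, (5S)-2-methyl-5-(prop-1-en-2-yl)cyclohex-2-en-1-one | CC(=C)[C@H]1CC=C(C)C(=O)C1 | starting material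
2 | 3-[(4-methoxybenzyl)oxy]propanal | O=CCCOCc1ccc(OC)cc1 | starting material
3 | aldol adduct: carvone bearing a 1-hydroxy-3-(PMB-oxy)propyl group on C1, trans to the isopropenyl group, both carbinol epimers | OC(CCOCc1ccc(OC)cc1)[C@@H]1[C@@H](C(C)=C)CC=C(C)C1=O | intermediate
4 | β-diketone: C2 ketone, C1 not fixed (keto and enol forms) | O=C(CCOCc1ccc(OC)cc1)C1[C@@H](C(C)=C)CC=C(C)C1=O | intermediate
5 | methylated diketone: quaternary C1, C15 methyl trans and C2 acyl chain cis to the C14 isopropenyl group | O=C(CCOCc1ccc(OC)cc1)[C@@]1(C)[C@@H](C(C)=C)CC=C(C)C1=O | intermediate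
6 | methoxy hydroperoxide: 5 with the isopropenyl group replaced by 1-hydroperoxy-1-methoxyethyl (epimers) | O=C(CCOCc1ccc(OC)cc1)[C@@]1(C)[C@@H](C(C)(OC)OO)CC=C(C)C1=O | intermediate
7 | C14 acetate: acetoxy cis to the C2 acyl chain, trans to C15 | O=C(CCOCc1ccc(OC)cc1)[C@@]1(C)[C@@H](OC(C)=O)CC=C(C)C1=O | intermediate
8 | C14 alcohol (β-hydroxy diketone) | O=C(CCOCc1ccc(OC)cc1)[C@@]1(C)[C@@H](O)CC=C(C)C1=O | intermediate
9 | syn-1,3-diol: (2R)-C2 carbinol and C14 carbinol, C10 enone, C4 PMB ether | COc1ccc(COCC[C@@H](O)[C@@]2(C)[C@@H](O)CC=C(C)C2=O)cc1 | intermediate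
10 | bis-TBS ether of 9 | COc1ccc(COCC[C@@H](O[Si](C)(C)C(C)(C)C)[C@@]2(C)[C@@H](O[Si](C)(C)C(C)(C)C)CC=C(C)C2=O)cc1 | intermediate
11 | epoxy ketone: C11–C12 epoxide trans to the C14 silyloxy group | COc1ccc(COCC[C@@H](O[Si](C)(C)C(C)(C)C)[C@@]2(C)[C@@H](O[Si](C)(C)C(C)(C)C)C[C@@H]3O[C@]3(C)C2=O)cc1 | intermediate
12 | allylic alcohol: C10=C11 alkene, C12 hydroxyl trans to the C14 silyloxy group | COc1ccc(COCC[C@@H](O[Si](C)(C)C(C)(C)C)[C@@]2(C)[C@@H](O[Si](C)(C)C(C)(C)C)C[C@H](O)C(C)=C2)cc1 | intermediate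
13 | allyloxyacetamide: C12–O–CH2–C(O)N(OMe)Me ether of 12 | COc1ccc(COCC[C@@H](O[Si](C)(C)C(C)(C)C)[C@@]2(C)[C@@H](O[Si](C)(C)C(C)(C)C)C[C@H](OCC(=O)N(C)OC)C(C)=C2)cc1 | intermediate
14 | α-hydroxy Weinreb amide: C10 and C9 configured as in the target, C11=C12 alkene, C8 = amide carbonyl | COc1ccc(COCC[C@@H](O[Si](C)(C)C(C)(C)C)[C@@]2(C)[C@@H](O[Si](C)(C)C(C)(C)C)CC=C(C)[C@@H]2[C@@H](O)C(=O)N(C)OC)cc1 | intermediate
15 | C9 2-naphthylmethyl ether of 14 | COc1ccc(COCC[C@@H](O[Si](C)(C)C(C)(C)C)[C@@]2(C)[C@@H](O[Si](C)(C)C(C)(C)C)CC=C(C)[C@@H]2[C@@H](OCc3ccc4ccccc4c3)C(=O)N(C)OC)cc1 | intermediate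
16 | tributyl(iodomethyl)stannane | CCCC[Sn](CCCC)(CCCC)CI | starting material
17 | 4-methoxybenzyl alcohol | COc1ccc(CO)cc1 | starting material
18 | tributyl{[(4-methoxybenzyl)oxy]methyl}stannane | CCCC[Sn](CCCC)(CCCC)COCc1ccc(OC)cc1 | intermediate
19 | α,α'-dialkoxy ketone: C8 ketone flanked by C9 (O-naphthylmethyl) and C7H2 (O-PMB) | COc1ccc(COCC[C@@H](O[Si](C)(C)C(C)(C)C)[C@@]2(C)[C@@H](O[Si](C)(C)C(C)(C)C)CC=C(C)[C@@H]2[C@@H](OCc3ccc4ccccc4c3)C(=O)COCc3ccc(OC)cc3)cc1 | intermediate
20 | tert-butyl propanoate | CCC(=O)OC(C)(C)C | starting material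
21 | (E)-1-tert-butoxy-1-(trimethylsilyloxy)prop-1-ene (methyl cis to O-tert-butyl) | C/C=C(\OC(C)(C)C)O[Si](C)(C)C | intermediate
22 | tertiary alcohol: C8 carbinol and C17 methine configured as in the target, C19 tert-butyl ester | COc1ccc(COCC[C@@H](O[Si](C)(C)C(C)(C)C)[C@@]2(C)[C@@H](O[Si](C)(C)C(C)(C)C)CC=C(C)[C@@H]2[C@@H](OCc3ccc4ccccc4c3)[C@@](O)(COCc3ccc(OC)cc3)[C@@H](C)C(=O)OC(C)(C)C)cc1 | intermediate
23 | C8 triethylsilyl ether of 22 | COc1ccc(COCC[C@@H](O[Si](C)(C)C(C)(C)C)[C@@]2(C)[C@@H](O[Si](C)(C)C(C)(C)C)CC=C(C)[C@@H]2[C@@H](OCc3ccc4ccccc4c3)[C@@](O[Si](CC)(CC)CC)(COCc3ccc(OC)cc3)[C@@H](C)C(=O)OC(C)(C)C)cc1 | intermediate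
24 | C4,C7-diol (both primary alcohols free) | OCC[C@@H](O[Si](C)(C)C(C)(C)C)[C@@]1(C)[C@@H](O[Si](C)(C)C(C)(C)C)CC=C(C)[C@@H]1[C@@H](OCc2ccc3ccccc3c2)[C@@](O[Si](CC)(CC)CC)(CO)[C@@H](C)C(=O)OC(C)(C)C | intermediate
25 | dialdehyde (C4 and C7 formyl groups) | O=CC[C@@H](O[Si](C)(C)C(C)(C)C)[C@@]1(C)[C@@H](O[Si](C)(C)C(C)(C)C)CC=C(C)[C@@H]1[C@@H](OCc2ccc3ccccc3c2)[C@@](O[Si](CC)(CC)CC)(C=O)[C@@H](C)C(=O)OC(C)(C)C | intermediate
26 | C4 mono-adduct: bromomagnesium alkoxide at C4 carrying the alkynylmagnesium bromide, C7 aldehyde intact (C4 epimers) | Br[Mg]C#CC(O[Mg]Br)C[C@@H](O[Si](C)(C)C(C)(C)C)[C@@]1(C)[C@@H](O[Si](C)(C)C(C)(C)C)CC=C(C)[C@@H]1[C@@H](OCc2ccc3ccccc3c2)[C@@](O[Si](CC)(CC)CC)(C=O)[C@@H](C)C(=O)OC(C)(C)C | intermediate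
27 | C7 mono-adduct: bromomagnesium alkoxide at C7 carrying the alkynylmagnesium bromide, C4 aldehyde intact (C7 epimers) | O=CC[C@@H](O[Si](C)(C)C(C)(C)C)[C@@]1(C)[C@@H](O[Si](C)(C)C(C)(C)C)CC=C(C)[C@@H]1[C@@H](OCc2ccc3ccccc3c2)[C@@](O[Si](CC)(CC)CC)(C(O[Mg]Br)C#C[Mg]Br)[C@@H](C)C(=O)OC(C)(C)C | intermediate
28 | macrocyclic yne-diol: ten-membered ring with C5≡C6, hydroxyls at C4 and C7 (epimer mixture) | OC1C[C@@H](O[Si](C)(C)C(C)(C)C)[C@@]2(C)[C@@H](O[Si](C)(C)C(C)(C)C)CC=C(C)[C@@H]2[C@@H](OCc2ccc3ccccc3c2)[C@](O[Si](CC)(CC)CC)([C@@H](C)C(=O)OC(C)(C)C)C(O)C#C1 | intermediate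
29 | yne-dione: C4 and C7 ketones flanking C5≡C6 | O=C1C[C@@H](O[Si](C)(C)C(C)(C)C)[C@@]2(C)[C@@H](O[Si](C)(C)C(C)(C)C)CC=C(C)[C@@H]2[C@@H](OCc2ccc3ccccc3c2)[C@](O[Si](CC)(CC)CC)([C@@H](C)C(=O)OC(C)(C)C)C(=O)C#C1 | intermediate
30 | (Z)-ene-dione: C5(C16 methyl)=C6H with C4 and C7 carbonyls cis | O=C1C[C@@H](O[Si](C)(C)C(C)(C)C)[C@@]2(C)[C@@H](O[Si](C)(C)C(C)(C)C)CC=C(C)[C@@H]2[C@@H](OCc2ccc3ccccc3c2)[C@](O[Si](CC)(CC)CC)([C@@H](C)C(=O)OC(C)(C)C)C(=O)/C=C1/C | intermediate
31 | hydroxy ene-dione: 30 with free C8 hydroxyl | O=C1C[C@@H](O[Si](C)(C)C(C)(C)C)[C@@]2(C)[C@@H](O[Si](C)(C)C(C)(C)C)CC=C(C)[C@@H]2[C@@H](OCc2ccc3ccccc3c2)[C@](O)([C@@H](C)C(=O)OC(C)(C)C)C(=O)/C=C1/C | intermediate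
32 | bridged hemiketal: 4,8-epoxy bridge, C4 hydroxyl, C5=C6 enone with C7 ketone | CC=1[C@]2(O)C[C@@H](O[Si](C)(C)C(C)(C)C)[C@@]3(C)[C@@H](O[Si](C)(C)C(C)(C)C)CC=C(C)[C@@H]3[C@@H](OCc4ccc5ccccc5c4)[C@](O2)([C@@H](C)C(=O)OC(C)(C)C)C(=O)C=1 | intermediate
33 | bridged pyranone: 4,8-epoxy bridge with C4–H as in the target, C5(Me)=C6 enone, C7 ketone | CC=1[C@@H]2C[C@@H](O[Si](C)(C)C(C)(C)C)[C@@]3(C)[C@@H](O[Si](C)(C)C(C)(C)C)CC=C(C)[C@@H]3[C@@H](OCc4ccc5ccccc5c4)[C@](O2)([C@@H](C)C(=O)OC(C)(C)C)C(=O)C=1 | intermediate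
34 | α-chloro ketone: C5=C16 methylene, C6 chloride as in the target, C7 ketone | C=C1[C@@H]2C[C@@H](O[Si](C)(C)C(C)(C)C)[C@@]3(C)[C@@H](O[Si](C)(C)C(C)(C)C)CC=C(C)[C@@H]3[C@@H](OCc4ccc5ccccc5c4)[C@](O2)([C@@H](C)C(=O)OC(C)(C)C)C(=O)[C@H]1Cl | intermediate
35 | diacetate: C2 and C14 acetates, C9 naphthylmethyl ether | C=C1[C@@H]2C[C@@H](OC(C)=O)[C@@]3(C)[C@@H](OC(C)=O)CC=C(C)[C@@H]3[C@@H](OCc4ccc5ccccc5c4)[C@](O2)([C@@H](C)C(=O)OC(C)(C)C)C(=O)[C@H]1Cl | intermediate
36 | C9 alcohol: free C9 hydroxyl, C7 ketone, tert-butyl ester | C=C1[C@@H]2C[C@@H](OC(C)=O)[C@@]3(C)[C@@H](OC(C)=O)CC=C(C)[C@@H]3[C@@H](O)[C@](O2)([C@@H](C)C(=O)OC(C)(C)C)C(=O)[C@H]1Cl | intermediate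
37 | hydroxy ester: C7 hydroxyl cis to the C17 side chain, tert-butyl ester | C=C1[C@@H]2C[C@@H](OC(C)=O)[C@@]3(C)[C@@H](OC(C)=O)CC=C(C)[C@@H]3[C@@H](O)[C@](O2)([C@@H](C)C(=O)OC(C)(C)C)[C@@H](O)[C@H]1Cl | intermediate
38 | CNP0198838.2, (1R,2R,4S,6S,7R,8R,9R,10S,14S,17R)-2,14-diacetoxy-6-chloro-4,8-epoxy-9-hydroxybriara-5(16),11-dien-19,7-olide | C=C1[C@@H]2C[C@@H](OC(C)=O)[C@@]3(C)[C@@H](OC(C)=O)CC=C(C)[C@@H]3[C@@H](O)[C@]3(O2)[C@@H](C)C(=O)O[C@H]3[C@H]1Cl | target

**Step count.** 28 steps in total. The longest linear sequence is 26 steps (steps 1–12, 14 and 16–28, from carvone).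

**Steps most likely to fail**

Step 20. Intermolecular addition of the mono-adduct to a second dialdehyde (oligomerisation), or capping of both aldehydes by two reagent molecules, may outrun closure of the strained ten-membered cycloalkyne. The fallback sets out from 25 and separates the two events. One equivalent of ethynylmagnesium bromide at −78 °C adds to the less hindered C4 aldehyde to give the terminal alkyne with the C7 aldehyde intact, propargylic alcohol F1. Slow addition of F1 to LiN(SiMe3)2 in THF at high dilution then forms the lithium acetylide and closes the ring onto C7 in a purely intramolecular step, returning to 28.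

Step 22. The methyl group may be delivered to the wrong alkyne terminus (C6 instead of C5), and the alkene geometry may scramble. The fallback sets out from 28 and makes the two ends chemically different. Et3SiCl/imidazole silylates only the unhindered C4 hydroxyl to give the mono-silyl ether F2. Dess–Martin oxidation gives the C7 mono-ynone F3, on which Me2CuLi can only add at C5, giving the γ-silyloxy enone F4. HF·pyridine removes both triethylsilyl groups, and the (Z)-γ-hydroxy enone cyclodehydrates to the 2,5-bridged 3-methylfuran, furanophane F5. Achmatowicz oxidation of this tertiary furyl carbinol (VO(acac)2, t-BuOOH, CH2Cl2) rejoins the route at hemiketal 32.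

Step 28. Hydride delivery from the open face may compete with the directed delivery from the C9 hydroxyl, and the freed acid may close onto the C9 hydroxyl instead of the C7 hydroxyl. The fallback sets out from 35, keeps C9 protected, and uses the open face deliberately. NaBH4/CeCl3 gives the C7 epimer, trans-chlorohydrin F6. NaH in THF closes the C6–C7 epoxide on the bridge face with loss of chloride, epoxide F7. CF3CO2H unmasks the acid, which opens the epoxide at C7 from the lower face (5-exo) to give the cis-fused lactone with a C6 hydroxyl on the bridge face, hydroxy lactone F8. PPh3/hexachloroacetone replaces that hydroxyl by chloride with inversion, giving the C9 naphthylmethyl ether of the target F9, and DDQ returns to 38.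

Further compounds
F1 | step 20 | C4 propargylic alcohol with terminal alkyne, C7 aldehyde intact (C4 epimers) | C#CC(O)C[C@@H](O[Si](C)(C)C(C)(C)C)[C@@]1(C)[C@@H](O[Si](C)(C)C(C)(C)C)CC=C(C)[C@@H]1[C@@H](OCc2ccc3ccccc3c2)[C@@](O[Si](CC)(CC)CC)(C=O)[C@@H](C)C(=O)OC(C)(C)C
F2 | step 22 | yne-diol 28 with C4 triethylsilyl ether and free C7 hydroxyl | CC[Si](CC)(CC)OC1C[C@@H](O[Si](C)(C)C(C)(C)C)[C@@]2(C)[C@@H](O[Si](C)(C)C(C)(C)C)CC=C(C)[C@@H]2[C@@H](OCc2ccc3ccccc3c2)[C@](O[Si](CC)(CC)CC)([C@@H](C)C(=O)OC(C)(C)C)C(O)C#C1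
F3 | step 22 | C7 mono-ynone with C4 triethylsilyl ether | CC[Si](CC)(CC)OC1C[C@@H](O[Si](C)(C)C(C)(C)C)[C@@]2(C)[C@@H](O[Si](C)(C)C(C)(C)C)CC=C(C)[C@@H]2[C@@H](OCc2ccc3ccccc3c2)[C@](O[Si](CC)(CC)CC)([C@@H](C)C(=O)OC(C)(C)C)C(=O)C#C1
F4 | step 22 | (Z)-enone with C16 methyl on C5, C4 triethylsilyl ether, C7 ketone | CC[Si](CC)(CC)OC1C[C@@H](O[Si](C)(C)C(C)(C)C)[C@@]2(C)[C@@H](O[Si](C)(C)C(C)(C)C)CC=C(C)[C@@H]2[C@@H](OCc2ccc3ccccc3c2)[C@](O[Si](CC)(CC)CC)([C@@H](C)C(=O)OC(C)(C)C)C(=O)/C=C1/C
F5 | step 22 | furanophane: 3-methylfuran bridging C4 and C7, free tertiary C8 hydroxyl | Cc1cc2oc1C[C@@H](O[Si](C)(C)C(C)(C)C)[C@@]3(C)[C@@H](O[Si](C)(C)C(C)(C)C)CC=C(C)[C@@H]3[C@@H](OCc3ccc4ccccc4c3)[C@]2(O)[C@@H](C)C(=O)OC(C)(C)C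
F6 | step 28 | trans-chlorohydrin: C7 hydroxyl on the bridge face, C6 chloride, C9 naphthylmethyl ether | C=C1[C@@H]2C[C@@H](OC(C)=O)[C@@]3(C)[C@@H](OC(C)=O)CC=C(C)[C@@H]3[C@@H](OCc4ccc5ccccc5c4)[C@](O2)([C@@H](C)C(=O)OC(C)(C)C)[C@H](O)[C@H]1Cl
F7 | step 28 | C6–C7 epoxide on the bridge face | C=C1[C@@H]2C[C@@H](OC(C)=O)[C@@]3(C)[C@@H](OC(C)=O)CC=C(C)[C@@H]3[C@@H](OCc4ccc5ccccc5c4)[C@](O2)([C@@H](C)C(=O)OC(C)(C)C)[C@@H]4O[C@H]14
F8 | step 28 | hydroxy lactone: 19,7-lactone as in the target, C6 hydroxyl on the bridge face | C=C1[C@@H]2C[C@@H](OC(C)=O)[C@@]3(C)[C@@H](OC(C)=O)CC=C(C)[C@@H]3[C@@H](OCc4ccc5ccccc5c4)[C@]3(O2)[C@@H](C)C(=O)O[C@H]3[C@@H]1O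
F9 | step 28 | C9 2-naphthylmethyl ether of the target | C=C1[C@@H]2C[C@@H](OC(C)=O)[C@@]3(C)[C@@H](OC(C)=O)CC=C(C)[C@@H]3[C@@H](OCc4ccc5ccccc5c4)[C@]3(O2)[C@@H](C)C(=O)O[C@H]3[C@H]1Cl
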